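Cuts (labdane numbering): the C8 formate and the C15 ester go first. C11–C12 is cut next (Wittig) and releases a C12–C16 chiral-pool piece. A C7 carbonyl and the C5–O bond are put back to reach an oxygen-bridged drimenal, then C5–C10 and C8–C9 are cut together (retro-[4+2]), and last C1–C10 and C4–C5.
Enabling feature: C8 of ring B carries a methyl group and an oxygen, the pattern found at C2 of 2-methylfuran, and the ring B run C8–C7–C6–C5 ends at the ring-fusion carbon C5. A 2,5-disubstituted furan therefore holds C5–C8 and O8, while C9=C10 is an enal hung on C5 through C4–C1 of ring A.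
Forward: tert-alkylation of 2-methylfuran (C4–C5), carbocupration (C1–C10) and redox adjustment give the (E)-enal, and rings A and B close in one cycloaddition. The side chain is then joined at C11=C12, the bridge is opened at C5–O through a C7 ketone, C7 is cleared and O8 is formylated.
Stereochemistry: C8, C9 and C10 (and, for the time being, C5) come from the cycloaddition, relative through the exo tether and the (E)-alkene, absolute through a chiral boron Lewis acid. C5–H is reset by α-face hydrogenation under control of three β-methyl groups, and C13 comes from (R)-2-methylsuccinic acid 4-methyl ester.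

Key step: step 8

Assumption: the enal face to which the furan adds is chosen by the catalyst enantiomer; the catalyst can be had from either enantiomer of α,α-diphenylprolinol.

Step 1
Reactants: 1 (R)-2-methylsuccinic acid 4-methyl ester
Product: 2 methyl (3R)-4-hydroxy-3-methylbutanoate
Conditions: BH3·SMe2, THF, 0 °C → rt; MeOH
Reagents that add atoms: none
Why: Chemoselective borane reduction, in which the free carboxylic acid reacts far faster than the methyl ester; the stereocentre that becomes C13 is not involved, and 2 is carried on crude so that lactonisation has no time to occur.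

Step 2
Reactants: 2 methyl (3R)-4-hydroxy-3-methylbutanoate
Product: 3 methyl (3R)-4-iodo-3-methylbutanoate
Conditions: PPh3, I2, imidazole, CH2Cl2, 0 °C → rt
Reagents that add atoms: iodine, II
Why: Appel-type iodination replaces the primary hydroxyl at C12 by SN2 displacement, leaves the neighbouring stereocentre and the ester alone and should outrun lactonisation.

Step 3
Reactants: 3 methyl (3R)-4-iodo-3-methylbutanoate
Product: 4 [(2R)-4-methoxy-2-methyl-4-oxobutyl]triphenylphosphonium iodide
Conditions: PPh3, MeCN, reflux
Reagents that add atoms: triphenylphosphine, c1ccc(cc1)P(c1ccccc1)c1ccccc1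
Why: SN2 quaternisation of triphenylphosphine by a primary, β-branched iodide, a standard entry to phosphonium salts of this chain type, changes no bond at the stereocentre.

Step 4
Reactants: 5 2-methylfuran; 6 5-bromo-2-methylpent-2-ene
Product: 7 2-(5-bromo-2-methylpentan-2-yl)-5-methylfuran
Conditions: CF3SO3H (5 mol%), 5 (5 equiv), CH2Cl2, −20 → 0 °C, slow addition of 6
Reagents that add atoms: none
Why: Friedel–Crafts alkylation, in which Markovnikov protonation of the trisubstituted alkene gives the tertiary cation at C4 and the free, most nucleophilic α-position of the furan (future C5) captures it; the primary bromide is inert to acid, and excess furan at low temperature should hold back dialkylation and furan oligomerisation.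

Step 5
Reactants: 7 2-(5-bromo-2-methylpentan-2-yl)-5-methylfuran; 8 ethyl but-2-ynoate
Product: 12 ethyl (2E)-3,7-dimethyl-7-(5-methylfuran-2-yl)oct-2-enoate, via Grignard reagent 9 (not isolated), via alkylcopper 10 (not isolated), via alkenylcopper 11 (not isolated)
Conditions: Mg, THF, rt; CuBr·SMe2, THF, −40 °C; 8, −78 °C; aq NH4Cl, −78 °C
Reagents that add atoms: none
Why: Stereospecific syn-carbocupration of an alkynoate delivers C1 to the β-carbon (C10) and copper to C9 on the same side, and protonation at −78 °C with retention puts the ester trans to the chain, which is the (E)-alkene that the cycloaddition needs.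

Step 6
Reactants: 12 ethyl (2E)-3,7-dimethyl-7-(5-methylfuran-2-yl)oct-2-enoate
Product: 13 (2E)-3,7-dimethyl-7-(5-methylfuran-2-yl)oct-2-en-1-ol
Conditions: i-Bu2AlH (2.2 equiv), CH2Cl2, −78 → 0 °C; aq potassium sodium tartrate
Reagents that add atoms: none
Why: 1,2-Reduction of an α,β-unsaturated ester by i-Bu2AlH stops at the allylic alcohol and touches neither the alkene geometry nor the furan.

Step 7
Reactants: 13 (2E)-3,7-dimethyl-7-(5-methylfuran-2-yl)oct-2-en-1-ol
Product: 14 (2E)-3,7-dimethyl-7-(5-methylfuran-2-yl)oct-2-enal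
Conditions: MnO2 (activated, excess), CH2Cl2, rt
Reagents that add atoms: none
Why: Selective allylic oxidation with activated MnO2 is neutral and heterogeneous, so neither the acid-sensitive furan nor the (E)-geometry should suffer.

Step 8
Reactants: 14 (2E)-3,7-dimethyl-7-(5-methylfuran-2-yl)oct-2-enal
Product: 15 (5R,8R,9R,10R)-5α,8α-epoxydrim-6-en-11-al (oxygen bridge α; C10 methyl and C9 formyl β, anti to the bridge)
Conditions: tetrahydro-1-(2-methylphenyl)-3,3-diphenyl-1H,3H-pyrrolo[1,2-c][1,3,2]oxazaborole (20 mol%, the enantiomer that delivers 15), HN(SO2CF3)2 (18 mol%), CH2Cl2 (0.02 M), −78 → −40 °C; Et3N, −78 °C; cold SiO2 plug, used at once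
Reagents that add atoms: none
Why: Proposed new method: the cationic boron binds the formyl oxygen of 14 and lowers the enal LUMO, so that a concerted, asynchronous [4+2] cycloaddition should join the β-carbon C10 to the tether-bearing furan carbon C5 and the α-carbon C9 to the methyl-bearing furan carbon C8; the closest known reaction types are MeAlCl2-promoted intramolecular furan Diels–Alder reactions of enones on all-carbon tethers and oxazaborolidinium-catalysed intermolecular Diels–Alder reactions of furans. Ring A closes as a six-membered carbocycle in the type 1 intramolecular mode (the C1–C4 tether links the diene terminus C5 to the dienophile carbon C10), and ring B is the cyclohexene C5–C6–C7–C8–C9–C10 made by the cycloaddition itself and spanned by the former furan oxygen. C5 and C8 are tied to one face by the oxygen bridge, the four-atom tether can reach only in the exo orientation (syn to the bridge), which fixes C10 with its methyl group anti to the bridge, and suprafacial addition to the (E)-alkene places the C9 formyl group cis to that methyl group, so the four centres are related as 5α,8α-O, 9β-CHO, 10β-CH3. The absolute sense rests on the catalyst enantiomer used, whose aryl groups screen one face of the s-trans enal held by B–O coordination and a formyl C–H···O contact, leaving the C9-Si/C10-Re face open to the furan. The step needs regio-, exo- and facial selectivity under kinetic control: the tether enforces the first two, the C4 gem-dimethyl group favours the folded rotamer (Thorpe–Ingold effect), and the low temperature with a cold amine quench should prevent cycloreversion, which would erode both conversion and enantiomeric purity.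

Step 9
Reactants: 15 5α,8α-epoxydrim-6-en-11-al; 4 [(2R)-4-methoxy-2-methyl-4-oxobutyl]triphenylphosphonium iodide
Product: 17 methyl (11Z,13R)-5α,8α-epoxylabda-6,11-dien-15-oate, via phosphorus ylide 16 (not isolated)
Conditions: 4 (1.5 equiv), NaN(SiMe3)2 (1.4 equiv), THF, 0 °C; 15, −78 → 0 °C
Reagents that add atoms: none
Why: Wittig olefination with a non-stabilised ylide of a standard chain type (P–C–C–C–CO2Me), which adds to aldehydes already at −78 °C and so should outrun enolisation at C9 and cycloreversion; the alkene geometry is of no consequence because this bond is saturated later, and C13 arrives intact from 4.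

Step 10
Reactants: 17 methyl (11Z,13R)-5α,8α-epoxylabda-6,11-dien-15-oate
Product: 19 methyl (11Z,13R)-5α,8α-epoxy-7α-hydroxylabd-11-en-15-oate, via C7 monoalkylborane 18 (not isolated)
Conditions: BH3·THF (1.1 equiv), THF, −20 → 0 °C; 30% H2O2, aq NaOAc, 0 °C
Reagents that add atoms: hydrogen peroxide, OO
Why: Hydroboration–oxidation, in which the strained C6=C7 bond should react first, from its open exo face (syn to the bridge, giving the 7α-alcohol with retention in the oxidation) and with boron at C7 because C6 lies next to C5 and the C4 gem-dimethyl group, while the C11=C12 bond, branched at both allylic carbons and tucked under the bicycle, and the ester are much slower, and buffered peroxide spares the ester.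

Step 11
Reactants: 19 methyl (11Z,13R)-5α,8α-epoxy-7α-hydroxylabd-11-en-15-oate
Product: 20 methyl (11Z,13R)-5α,8α-epoxy-7-oxolabd-11-en-15-oate
Conditions: 1,1,1-triacetoxy-1,1-dihydro-1,2-benziodoxol-3(1H)-one (DMP), CH2Cl2, rt
Reagents that add atoms: none
Why: Dess–Martin oxidation of a secondary alcohol runs under nearly neutral conditions that alkene, ester and oxygen bridge tolerate, and it erases the C7 stereocentre on purpose.

Step 12
Reactants: 20 methyl (11Z,13R)-5α,8α-epoxy-7-oxolabd-11-en-15-oate
Product: 22 methyl (11Z,13R)-7-oxo-8α-(triethylsilyloxy)labda-5,11-dien-15-oate, via 8α-hydroxy enone 21 (not isolated)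
Conditions: DBU (0.3 equiv), CH2Cl2, rt; 2,6-lutidine, Et3SiOSO2CF3, 0 °C
Reagents that add atoms: triethylsilyl trifluoromethanesulfonate, CC[Si](CC)(CC)OS(=O)(=O)C(F)(F)F
Why: E1cB β-elimination followed by silylation: the ketone can enolise only toward C6 because C8 is fully substituted, so the enolate can expel only the C5–O bond (helped by release of bicyclic strain and by conjugation), the C8–O bond and its configuration stay, and the silyl triflate/lutidine pair is the standard way to cap a hindered tertiary carbinol.

Step 13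
Reactants: 22 methyl (11Z,13R)-7-oxo-8α-(triethylsilyloxy)labda-5,11-dien-15-oate
Product: 23 methyl (13S)-7-oxo-8α-(triethylsilyloxy)-5α-labdan-15-oate
Conditions: H2 (5 bar), PtO2, EtOAc, rt, stopped after two equivalents of H2
Reagents that add atoms: none
Why: Heterogeneous hydrogenation of both C=C bonds, in which hydrogen should reach C5=C6 from the α face because the β face carries the axial methyl groups at C4, C8 and C10, setting 5α-H (trans-decalin); platinum is preferred to palladium because it copes with hindered alkenes and causes little double-bond migration, which protects the allylic C13 centre (its descriptor changes from R to S only through CIP ranking), and the ketone beside the fully substituted C8 is reduced far more slowly.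

Step 14
Reactants: 23 methyl (13S)-7-oxo-8α-(triethylsilyloxy)-5α-labdan-15-oate
Product: 25 methyl (13S)-8α-(triethylsilyloxy)-7-(trifluoromethylsulfonyloxy)labd-6-en-15-oate, via potassium enolate 24 (not isolated)
Conditions: KN(SiMe3)2 (1.1 equiv), THF, −78 °C; N-(5-chloropyridin-2-yl)bis(trifluoromethanesulfonimide), −78 → −20 °C
Reagents that add atoms: N-(5-chloropyridin-2-yl)bis(trifluoromethanesulfonimide), O=S(=O)(N(c1ccc(Cl)cn1)S(=O)(=O)C(F)(F)F)C(F)(F)F
Why: Enol triflate formation: the ketone, more acidic than the ester by several pK units and enolisable only at C6, is deprotonated selectively at −78 °C and the enolate oxygen is sulfonylated by the N-pyridyl triflimide, with the silyl ether keeping O8 out of play.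

Step 15
Reactants: 25 methyl (13S)-8α-(triethylsilyloxy)-7-(trifluoromethylsulfonyloxy)labd-6-en-15-oate
Product: 26 methyl (13S)-8α-(triethylsilyloxy)labdan-15-oate
Conditions: H2 (1 bar), PtO2, Li2CO3, EtOAc, rt
Reagents that add atoms: none
Why: Hydrogenolysis–hydrogenation of an enol triflate over platinum is a known way from a ketone to a methylene group; Li2CO3 takes up the triflic acid so that the tertiary silyl ether is not ionised, and no stereocentre is formed.

Step 16
Reactants: 26 methyl (13S)-8α-(triethylsilyloxy)labdan-15-oate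
Product: 28 (13S)-8α-hydroxylabdan-15-oic acid (labdanolic acid), via methyl labdanolate 27 (not isolated)
Conditions: n-Bu4NF, THF, 50 °C; LiOH, MeOH–H2O, rt; 1 M HCl, 0 °C
Reagents that add atoms: lithium hydroxide, [Li+].[OH-]
Why: Fluoride-induced desilylation cleaves only the Si–O bond and saponification (BAc2) then cleaves only the acyl–OMe bond of the unhindered ester, so no bond at a stereocentre is touched.

Step 17
Reactants: 28 (13S)-8α-hydroxylabdan-15-oic acid
Product: 29 (13S)-8α-formyloxylabdan-15-oic acid (CNP0465436.1)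
Conditions: acetic formic anhydride (freshly prepared), pyridine, CH2Cl2, 0 °C → rt; H2O
Reagents that add atoms: acetic formic anhydride, CC(=O)OC=O
Why: O-Formylation with a mixed anhydride: the formyl carbon is the more electrophilic and the smallest acyl group available, so it should reach even the hindered tertiary 8α-hydroxyl, the C8–O bond is not broken so the configuration holds, the non-acidic medium avoids dehydration, and any acylation of the carboxyl group is undone by the water quench.

Compound list
1 | (R)-2-methylsuccinic acid 4-methyl ester | C[C@@H](C(=O)O)CC(=O)OC | starting material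
2 | methyl (3R)-4-hydroxy-3-methylbutanoate | C[C@@H](CO)CC(=O)OC | intermediate
3 | methyl (3R)-4-iodo-3-methylbutanoate | C[C@@H](CI)CC(=O)OC | intermediate
4 | [(2R)-4-methoxy-2-methyl-4-oxobutyl]triphenylphosphonium iodide | C[C@@H](C[P+](c1ccccc1)(c1ccccc1)c1ccccc1)CC(=O)OC.[I-] | intermediate
5 | 2-methylfuran | Cc1ccco1 | starting material
6 | 5-bromo-2-methylpent-2-ene | CC(C)=CCCBr | starting material
7 | 2-(5-bromo-2-methylpentan-2-yl)-5-methylfuran | Cc1ccc(o1)C(C)(C)CCCBr | intermediate
8 | ethyl but-2-ynoate | CC#CC(=O)OCC | starting material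
9 | [4-methyl-4-(5-methylfuran-2-yl)pentyl]magnesium bromide | Cc1ccc(o1)C(C)(C)CCC[Mg]Br | intermediate
10 | [4-methyl-4-(5-methylfuran-2-yl)pentyl]copper | Cc1ccc(o1)C(C)(C)CCC[Cu] | intermediate
11 | ethyl (2Z)-2-cuprio-3,7-dimethyl-7-(5-methylfuran-2-yl)oct-2-enoate | CCOC(=O)/C([Cu])=C(\C)CCCC(C)(C)c1ccc(C)o1 | intermediate
12 | ethyl (2E)-3,7-dimethyl-7-(5-methylfuran-2-yl)oct-2-enoate | CCOC(=O)/C=C(\C)CCCC(C)(C)c1ccc(C)o1 | intermediate
13 | (2E)-3,7-dimethyl-7-(5-methylfuran-2-yl)oct-2-en-1-ol | OC/C=C(\C)CCCC(C)(C)c1ccc(C)o1 | intermediate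
14 | (2E)-3,7-dimethyl-7-(5-methylfuran-2-yl)oct-2-enal | O=C/C=C(\C)CCCC(C)(C)c1ccc(C)o1 | intermediate
15 | (5R,8R,9R,10R)-5α,8α-epoxydrim-6-en-11-al | O=C[C@@H]1[C@@]2(C)CCCC(C)(C)[C@]23C=C[C@@]1(C)O3 | intermediate
16 | methyl (3R)-3-methyl-4-(triphenyl-λ5-phosphanylidene)butanoate | C[C@@H](C=P(c1ccccc1)(c1ccccc1)c1ccccc1)CC(=O)OC | intermediate
17 | methyl (11Z,13R)-5α,8α-epoxylabda-6,11-dien-15-oate | C[C@@H](/C=C\[C@@H]1[C@@]2(C)CCCC(C)(C)[C@]23C=C[C@@]1(C)O3)CC(=O)OC | intermediate
18 | methyl (11Z,13R)-7α-boranyl-5α,8α-epoxylabd-11-en-15-oate | C[C@@H](/C=C\[C@@H]1[C@@]2(C)CCCC(C)(C)[C@]23C[C@@H](B)[C@@]1(C)O3)CC(=O)OC | intermediate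
19 | methyl (11Z,13R)-5α,8α-epoxy-7α-hydroxylabd-11-en-15-oate | C[C@@H](/C=C\[C@@H]1[C@@]2(C)CCCC(C)(C)[C@]23C[C@@H](O)[C@@]1(C)O3)CC(=O)OC | intermediate
20 | methyl (11Z,13R)-5α,8α-epoxy-7-oxolabd-11-en-15-oate | C[C@@H](/C=C\[C@@H]1[C@@]2(C)CCCC(C)(C)[C@]23CC(=O)[C@@]1(C)O3)CC(=O)OC | intermediate
21 | methyl (11Z,13R)-8α-hydroxy-7-oxolabda-5,11-dien-15-oate | C[C@@H](/C=C\[C@@H]1[C@@]2(C)CCCC(C)(C)C2=CC(=O)[C@@]1(C)O)CC(=O)OC | intermediate
22 | methyl (11Z,13R)-7-oxo-8α-(triethylsilyloxy)labda-5,11-dien-15-oate | C[C@@H](/C=C\[C@@H]1[C@@]2(C)CCCC(C)(C)C2=CC(=O)[C@@]1(C)O[Si](CC)(CC)CC)CC(=O)OC | intermediate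
23 | methyl (13S)-7-oxo-8α-(triethylsilyloxy)-5α-labdan-15-oate | C[C@@H](CC[C@@H]1[C@@]2(C)CCCC(C)(C)[C@@H]2CC(=O)[C@@]1(C)O[Si](CC)(CC)CC)CC(=O)OC | intermediate
24 | potassium C6=C7 enolate of 23 | C[C@@H](CC[C@@H]1[C@@]2(C)CCCC(C)(C)[C@@H]2C=C([O-])[C@@]1(C)O[Si](CC)(CC)CC)CC(=O)OC.[K+] | intermediate
25 | methyl (13S)-8α-(triethylsilyloxy)-7-(trifluoromethylsulfonyloxy)labd-6-en-15-oate | C[C@@H](CC[C@@H]1[C@@]2(C)CCCC(C)(C)[C@@H]2C=C(OS(=O)(=O)C(F)(F)F)[C@@]1(C)O[Si](CC)(CC)CC)CC(=O)OC | intermediate
26 | methyl (13S)-8α-(triethylsilyloxy)labdan-15-oate | C[C@@H](CC[C@@H]1[C@@]2(C)CCCC(C)(C)[C@@H]2CC[C@@]1(C)O[Si](CC)(CC)CC)CC(=O)OC | intermediate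
27 | methyl (13S)-8α-hydroxylabdan-15-oate (methyl labdanolate) | C[C@@H](CC[C@@H]1[C@@]2(C)CCCC(C)(C)[C@@H]2CC[C@@]1(C)O)CC(=O)OC | intermediate
28 | (13S)-8α-hydroxylabdan-15-oic acid (labdanolic acid) | C[C@@H](CC[C@@H]1[C@@]2(C)CCCC(C)(C)[C@@H]2CC[C@@]1(C)O)CC(=O)O | intermediate
29 | (13S)-8α-formyloxylabdan-15-oic acid (CNP0465436.1) | C[C@@H](CC[C@@H]1[C@@]2(C)CCCC(C)(C)[C@@H]2CC[C@@]1(C)OC=O)CC(=O)O | target

Total step count: 17. Longest linear sequence: 14 (steps 4–17; steps 1–3 form the side branch).

Steps most likely to fail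

Step 8. The equilibrium may stay on the side of the furan, because three adjoining fully substituted carbons (C4, C5, C10) are created. The catalyst may also discriminate poorly between the two enal faces, and slow cycloreversion would wash out enantiomeric purity. The fallback uses known chemistry only and runs from 14 back to 17. The cycloaddition is run with a full equivalent of MeAlCl2 in CH2Cl2 at −78 °C, the established way of driving intramolecular furan Diels–Alder reactions on all-carbon tethers. This should give 15 as a racemate, that is together with its mirror image ent-5α,8α-epoxydrim-6-en-11-al F1. The mixture is olefinated at once with the enantiopure ylide 16 as in step 9, so that the C13 centre serves as a covalently bound resolving element across the short alkene. Compound 17 is then separated by chromatography from the diastereomeric ester on the mirror-image bicycle F2, and the route continues from 17.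

Step 9. Addition of the ylide to a formyl group wedged between the fully substituted C8 and C10 may be slow. On warming, cycloreversion, epimerisation at C9 or base-induced expulsion of the bridge oxygen from C8 may take over. The fallback runs from 15 back to 22 and postpones the olefination until the bridge is gone.
- NaBH4 in MeOH–CH2Cl2 at −78 °C reduces 15 to 5α,8α-epoxydrim-6-en-11-ol F3, and Et3SiCl/imidazole gives 11-(triethylsilyloxy)-5α,8α-epoxydrim-6-ene F4.
- The chemistry of steps 10–12 is then run on this simpler alkene, which holds no second C=C bond. BH3·THF gives the C7 monoalkylborane F5, buffered H2O2 gives 11-(triethylsilyloxy)-5α,8α-epoxydriman-7α-ol F6, and DMP gives 11-(triethylsilyloxy)-5α,8α-epoxydriman-7-one F7.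
- DBU gives 8α-hydroxy-11-(triethylsilyloxy)drim-5-en-7-one F8, and Et3SiOSO2CF3/2,6-lutidine gives 8α,11-bis(triethylsilyloxy)drim-5-en-7-one F9.
- Swern conditions ((COCl)2, DMSO, Et3N) are known to oxidise primary triethylsilyl ethers directly while leaving hindered ones alone. They turn F9 into 7-oxo-8α-(triethylsilyloxy)drim-5-en-11-al F10, which can no longer cyclorevert.
- The Wittig reaction of F10 with 16 takes place at the aldehyde and leaves the hindered enone untouched, giving 22.

Step 10. Boron may go to C6, which would later break the wrong C–O bond, or to the C11=C12 alkene. The fallback runs from 15 back to 20 and delivers oxygen to C7 intramolecularly from C11, which sits on the endo face directly below C7.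
- Pinnick oxidation (NaClO2, NaH2PO4, 2-methylbut-2-ene) gives 5α,8α-epoxydrim-6-en-11-oic acid F11.
- Iodolactonisation (I2, KI, NaHCO3), the classical reaction of endo-norbornenecarboxylic acids, can close only the five-membered lactone onto C7. It gives 6α-iodo-5α,8α-epoxydriman-11,7β-olide F12 and at the same time ends any cycloreversion.
- n-Bu3SnH with 2,2'-azobis(2-methylpropionitrile) removes the iodine to give 5α,8α-epoxydriman-11,7β-olide F13, and i-Bu2AlH at −78 °C gives the lactol 5α,8α:7β,11-diepoxydriman-11-ol F14.
- Excess ylide 16 opens the lactol to methyl (11Z,13R)-5α,8α-epoxy-7β-hydroxylabd-11-en-15-oate F15, and DMP oxidation gives 20.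

Further compounds
F1 | step 8 | ent-5α,8α-epoxydrim-6-en-11-al (mirror image of 15, formed with it as the racemate) | O=C[C@H]1[C@]2(C)CCCC(C)(C)[C@@]23C=C[C@]1(C)O3
F2 | step 8 | diastereomer of 17 with (13R) side chain on the mirror-image bicycle | C[C@@H](/C=C\[C@H]1[C@]2(C)CCCC(C)(C)[C@@]23C=C[C@]1(C)O3)CC(=O)OC
F3 | step 9 | 5α,8α-epoxydrim-6-en-11-ol | OC[C@@H]1[C@@]2(C)CCCC(C)(C)[C@]23C=C[C@@]1(C)O3
F4 | step 9 | 11-(triethylsilyloxy)-5α,8α-epoxydrim-6-ene | CC[Si](CC)(CC)OC[C@@H]1[C@@]2(C)CCCC(C)(C)[C@]23C=C[C@@]1(C)O3
F5 | step 9 | 7α-boranyl-11-(triethylsilyloxy)-5α,8α-epoxydrimane | CC[Si](CC)(CC)OC[C@@H]1[C@@]2(C)CCCC(C)(C)[C@]23C[C@@H](B)[C@@]1(C)O3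
F6 | step 9 | 11-(triethylsilyloxy)-5α,8α-epoxydriman-7α-ol | CC[Si](CC)(CC)OC[C@@H]1[C@@]2(C)CCCC(C)(C)[C@]23C[C@@H](O)[C@@]1(C)O3
F7 | step 9 | 11-(triethylsilyloxy)-5α,8α-epoxydriman-7-one | CC[Si](CC)(CC)OC[C@@H]1[C@@]2(C)CCCC(C)(C)[C@]23CC(=O)[C@@]1(C)O3
F8 | step 9 | 8α-hydroxy-11-(triethylsilyloxy)drim-5-en-7-one | CC[Si](CC)(CC)OC[C@@H]1[C@@]2(C)CCCC(C)(C)C2=CC(=O)[C@@]1(C)O
F9 | step 9 | 8α,11-bis(triethylsilyloxy)drim-5-en-7-one | CC[Si](CC)(CC)OC[C@@H]1[C@@]2(C)CCCC(C)(C)C2=CC(=O)[C@@]1(C)O[Si](CC)(CC)CC
F10 | step 9 | 7-oxo-8α-(triethylsilyloxy)drim-5-en-11-al | O=C[C@@H]1[C@@]2(C)CCCC(C)(C)C2=CC(=O)[C@@]1(C)O[Si](CC)(CC)CC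
F11 | step 10 | 5α,8α-epoxydrim-6-en-11-oic acid | OC(=O)[C@@H]1[C@@]2(C)CCCC(C)(C)[C@]23C=C[C@@]1(C)O3
F12 | step 10 | 6α-iodo-5α,8α-epoxydriman-11,7β-olide | O=C4[C@@H]1[C@@]2(C)CCCC(C)(C)[C@]23[C@@H](I)[C@H](O4)[C@@]1(C)O3
F13 | step 10 | 5α,8α-epoxydriman-11,7β-olide | O=C4[C@@H]1[C@@]2(C)CCCC(C)(C)[C@]23C[C@H](O4)[C@@]1(C)O3
F14 | step 10 | 5α,8α:7β,11-diepoxydriman-11-ol (lactol, both C11 anomers) | OC4[C@@H]1[C@@]2(C)CCCC(C)(C)[C@]23C[C@H](O4)[C@@]1(C)O3
F15 | step 10 | methyl (11Z,13R)-5α,8α-epoxy-7β-hydroxylabd-11-en-15-oate | C[C@@H](/C=C\[C@@H]1[C@@]2(C)CCCC(C)(C)[C@]23C[C@H](O)[C@@]1(C)O3)CC(=O)OC
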